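**Plan**

- Last cut: the three phenols are traced back to benzyl ethers and the CH2–CH2 unit of the chroman to a 2H-chromene alkene, so that one hydrogenation finishes the synthesis.
- Ring C is cut at C3–C4 and at O1–C2. C4 is the benzoyl carbon of ring A, C3 carries ring B, and C2 is an aldehyde-level carbon bound to O1, so the pyranone opens to a 2-acetoxy-4,6-bis(benzyloxy)benzoyl chloride and the morpholine enamine of a ring B arylacetaldehyde.
- The enamine goes back by one-carbon homologation to a 2,2-dimethyl-2H-chromene-5-carbaldehyde, whose pyran ring is cut at O–CMe2 and at the aryl–vinyl bond (aryl propargyl ether Claisen rearrangement).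
- Forward order: ring A is bought, the pyran ring on ring B is built first, ring C closes in the convergent step, and the pyran ring is saturated last.
- The target has no stereocentre. The E enamine double bond is set thermodynamically and disappears in the ring closure.

Key step: step 10

Remark on the chemistry: the pyran double bond of ring B is carried as a spectator through the key step, because the closing hydrogenation removes it together with the benzyl groups; no alkene then has to be reduced next to an aryl benzyl ether and an aldehyde.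

**Route**

Step 1
Reactants: 1 methyl 2,4,6-trihydroxybenzoate
Product: 2 methyl 2,4-bis(benzyloxy)-6-hydroxybenzoate
Conditions: BnBr (2.1 equiv), K2CO3 (2.2 equiv), acetone, reflux
Reagents that add atoms: benzyl bromide, BrCc1ccccc1
Why: Williamson etherification takes the para hydroxyl and one ortho hydroxyl, while the remaining ortho hydroxyl is held in a hydrogen bond to the ester carbonyl and is the least nucleophilic.

Step 2
Reactants: 2 methyl 2,4-bis(benzyloxy)-6-hydroxybenzoate
Product: 3 2,4-bis(benzyloxy)-6-hydroxybenzoic acid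
Conditions: KOH (6 equiv), EtOH/H2O 4:1, reflux; then 1 M HCl, 0 °C, to pH 3
Reagents that add atoms: potassium hydroxide, [K+].[OH-]
Why: Ester saponification of the hindered salicylate needs heat, the carboxylate is stable under base, and cold acidification should limit decarboxylation of the electron-rich acid.

Step 3
Reactants: 3 2,4-bis(benzyloxy)-6-hydroxybenzoic acid
Product: 4 2-acetoxy-4,6-bis(benzyloxy)benzoic acid
Conditions: Ac2O (2.5 equiv), pyridine, DMAP (cat.), CH2Cl2, 0 °C to rt; then H2O, rt, 30 min
Reagents that add atoms: acetic anhydride, CC(=O)OC(C)=O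
Why: DMAP-catalysed O-acetylation of a salicylic acid (the aspirin-type reaction) should cap the phenol, and any mixed anhydride at the carboxyl group is hydrolysed in the aqueous stir.

Step 4
Reactants: 4 2-acetoxy-4,6-bis(benzyloxy)benzoic acid
Product: 5 2-acetoxy-4,6-bis(benzyloxy)benzoyl chloride
Conditions: (COCl)2 (1.5 equiv), DMF (cat.), CH2Cl2, 0 °C to rt; evaporated and used crude the same day
Reagents that add atoms: oxalyl chloride, ClC(=O)C(Cl)=O
Why: Acid chloride formation through the catalytic Vilsmeier-type chloroiminium ion runs at low temperature and should leave the aryl acetate and the benzyl ethers untouched.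

Step 5
Reactants: 6 4-(benzyloxy)-3-hydroxybenzaldehyde; 7 3-chloro-3-methylbut-1-yne
Product: 8 4-(benzyloxy)-3-[(2-methylbut-3-yn-2-yl)oxy]benzaldehyde
Conditions: K2CO3 (2 equiv), KI (cat.), CuI (cat.), DMF, 60 °C
Reagents that add atoms: none
Why: Copper-catalysed propargylic etherification of a phenoxide with a tertiary propargylic chloride proceeds through an ionised copper acetylide, and the phenol is the only nucleophile present.

Step 6
Reactants: 8 4-(benzyloxy)-3-[(2-methylbut-3-yn-2-yl)oxy]benzaldehyde
Product: 9 8-(benzyloxy)-2,2-dimethyl-2H-chromene-5-carbaldehyde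
Conditions: N,N-diethylaniline, 190 °C
Reagents that add atoms: none
Why: The aryl propargyl ether Claisen rearrangement goes to the only free ortho carbon (the other carries the benzyloxy group), and enolisation, 1,5-hydrogen shift and oxa-6π electrocyclisation then give the 2,2-dimethyl-2H-chromene.

Step 7
Reactants: 9 8-(benzyloxy)-2,2-dimethyl-2H-chromene-5-carbaldehyde
Product: 10 8-(benzyloxy)-5-(2-methoxyethenyl)-2,2-dimethyl-2H-chromene (E/Z mixture)
Conditions: (methoxymethyl)triphenylphosphonium chloride (1.5 equiv), KOtBu (1.5 equiv), THF, 0 °C to rt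
Reagents that add atoms: (methoxymethyl)triphenylphosphonium chloride, COC[P+](c1ccccc1)(c1ccccc1)c1ccccc1.[Cl-]
Why: Wittig olefination with the methoxymethyl ylide adds the carbon that becomes C2, and the E/Z mixture is of no consequence because both isomers hydrolyse to the same aldehyde.

Step 8
Reactants: 10 8-(benzyloxy)-5-(2-methoxyethenyl)-2,2-dimethyl-2H-chromene
Product: 11 2-[8-(benzyloxy)-2,2-dimethyl-2H-chromen-5-yl]acetaldehyde
Conditions: 1 M aq. HCl, THF, rt; crude aldehyde taken on at once
Reagents that add atoms: water, O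
Why: Acid-catalysed enol ether hydrolysis (C-protonation, hydration of the oxocarbenium ion, loss of methanol) is fast under dilute acid, which the benzyl ether and the chromene should tolerate for a short time.

Step 9
Reactants: 11 2-[8-(benzyloxy)-2,2-dimethyl-2H-chromen-5-yl]acetaldehyde; 12 morpholine
Product: 13 4-[(E)-2-[8-(benzyloxy)-2,2-dimethyl-2H-chromen-5-yl]ethenyl]morpholine
Conditions: morpholine (1.3 equiv), 4 Å molecular sieves, toluene, rt; filtered, concentrated and used crude
Reagents that add atoms: none
Why: Enamine condensation of an enolisable aldehyde with a secondary amine is driven by removal of water, and the aryl-conjugated E isomer is the thermodynamic product.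

Step 10
Reactants: 5 2-acetoxy-4,6-bis(benzyloxy)benzoyl chloride; 13 4-[(E)-2-[8-(benzyloxy)-2,2-dimethyl-2H-chromen-5-yl]ethenyl]morpholine
Product: 16 5,7-bis(benzyloxy)-3-[8-(benzyloxy)-2,2-dimethyl-2H-chromen-5-yl]-4H-chromen-4-one, via acetoxy enaminone 14 (not isolated), via hydroxy enaminone 15 (not isolated)
Conditions: Et3N (1.2 equiv), CH2Cl2, 0 °C to 40 °C; then HCl (1.25 M in MeOH), 50 °C
Reagents that add atoms: none
Why: The nucleophilic β-carbon of enamine 13 attacks acid chloride 5 and Et3N removes the proton from the resulting iminium ion, giving the vinylogous amide 14 with the new C3–C4 bond and ring B on the carbon next to the ketone. Methanolic HCl then transesterifies the aryl acetate to methyl acetate, and the freed phenol of 15 adds to the protonated enaminone carbon and expels morpholine, so that O1–C2 forms and ring C closes by a 6-endo-trig addition–elimination. The closest known reaction type is the chromone synthesis from enamines and O-acetylsalicyloyl chlorides, together with the acid cyclisation of 2-hydroxyaryl enaminones. No stereocentre is formed, and the double-bond geometry of 14 does not matter because the iminium intermediate rotates freely before closure. The step needs C-acylation over N-acylation and attack at the acid chloride over the acetate: N-acylation of the tertiary enamine gives only a reversible acylammonium ion that passes the acyl group on to carbon, and the acid chloride is by far the stronger electrophile while the acetate keeps the ortho phenol from being acylated.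

Step 11
Reactants: 16 5,7-bis(benzyloxy)-3-[8-(benzyloxy)-2,2-dimethyl-2H-chromen-5-yl]-4H-chromen-4-one
Product: 17 5,7-dihydroxy-3-(8-hydroxy-2,2-dimethyl-3,4-dihydro-2H-chromen-5-yl)-4H-chromen-4-one
Conditions: H2 (1 atm), 10% Pd/C, EtOAc/MeOH 1:1, rt; stopped after uptake of four equivalents of H2
Reagents that add atoms: none
Why: Catalytic hydrogenolysis cleaves the three aryl benzyl ethers and the same catalyst hydrogenates the cis-disubstituted styrenic chromene alkene, while the trisubstituted vinylogous ester C2=C3 of the pyranone should react much more slowly.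

**Compound list**

1 | methyl 2,4,6-trihydroxybenzoate | COC(=O)c1c(O)cc(O)cc1O | starting material
2 | methyl 2,4-bis(benzyloxy)-6-hydroxybenzoate | COC(=O)c1c(O)cc(OCc2ccccc2)cc1OCc1ccccc1 | intermediate
3 | 2,4-bis(benzyloxy)-6-hydroxybenzoic acid | OC(=O)c1c(O)cc(OCc2ccccc2)cc1OCc1ccccc1 | intermediate
4 | 2-acetoxy-4,6-bis(benzyloxy)benzoic acid | CC(=O)Oc1cc(OCc2ccccc2)cc(OCc2ccccc2)c1C(O)=O | intermediate
5 | 2-acetoxy-4,6-bis(benzyloxy)benzoyl chloride | CC(=O)Oc1cc(OCc2ccccc2)cc(OCc2ccccc2)c1C(Cl)=O | intermediate
6 | 4-(benzyloxy)-3-hydroxybenzaldehyde | O=Cc1ccc(OCc2ccccc2)c(O)c1 | starting material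
7 | 3-chloro-3-methylbut-1-yne | CC(C)(Cl)C#C | starting material
8 | 4-(benzyloxy)-3-[(2-methylbut-3-yn-2-yl)oxy]benzaldehyde | O=Cc1ccc(OCc2ccccc2)c(OC(C)(C)C#C)c1 | intermediate
9 | 8-(benzyloxy)-2,2-dimethyl-2H-chromene-5-carbaldehyde | O=Cc1ccc(OCc2ccccc2)c2OC(C)(C)C=Cc12 | intermediate
10 | 8-(benzyloxy)-5-(2-methoxyethenyl)-2,2-dimethyl-2H-chromene (E/Z mixture) | COC=Cc1ccc(OCc2ccccc2)c2OC(C)(C)C=Cc12 | intermediate
11 | 2-[8-(benzyloxy)-2,2-dimethyl-2H-chromen-5-yl]acetaldehyde | O=CCc1ccc(OCc2ccccc2)c2OC(C)(C)C=Cc12 | intermediate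
12 | morpholine | C1COCCN1 | starting material
13 | 4-[(E)-2-[8-(benzyloxy)-2,2-dimethyl-2H-chromen-5-yl]ethenyl]morpholine | O1CCN(CC1)/C=C/c1ccc(OCc2ccccc2)c2OC(C)(C)C=Cc12 | intermediate
14 | 3,5-bis(benzyloxy)-2-{2-[8-(benzyloxy)-2,2-dimethyl-2H-chromen-5-yl]-3-(morpholin-4-yl)prop-2-enoyl}phenyl acetate (double-bond geometry not fixed) | CC(=O)Oc1cc(OCc2ccccc2)cc(OCc2ccccc2)c1C(=O)C(=CN1CCOCC1)c1ccc(OCc2ccccc2)c2OC(C)(C)C=Cc12 | intermediate (not isolated)
15 | 1-[2,4-bis(benzyloxy)-6-hydroxyphenyl]-2-[8-(benzyloxy)-2,2-dimethyl-2H-chromen-5-yl]-3-(morpholin-4-yl)prop-2-en-1-one (double-bond geometry not fixed) | Oc1cc(OCc2ccccc2)cc(OCc2ccccc2)c1C(=O)C(=CN1CCOCC1)c1ccc(OCc2ccccc2)c2OC(C)(C)C=Cc12 | intermediate (not isolated)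
16 | 5,7-bis(benzyloxy)-3-[8-(benzyloxy)-2,2-dimethyl-2H-chromen-5-yl]-4H-chromen-4-one | CC1(C)C=Cc2c(-c3coc4cc(OCc5ccccc5)cc(OCc5ccccc5)c4c3=O)ccc(OCc3ccccc3)c2O1 | intermediate
17 | 5,7-dihydroxy-3-(8-hydroxy-2,2-dimethyl-3,4-dihydro-2H-chromen-5-yl)-4H-chromen-4-one (CNP0078088.0) | CC1(C)CCc2c(-c3coc4cc(O)cc(O)c4c3=O)ccc(O)c2O1 | target

**Totals**

Total step count: 11. Longest linear sequence: 7 steps (steps 5 to 11, from 6).

**Steps most likely to fail**

Step 10. The C-acylation may be slow because the acid chloride is flanked by two ortho substituents and the aryl-conjugated enamine is a weak nucleophile; the acetyl group may be lost or the enamine hydrolysed before the C3–C4 bond forms. The fallback leaves the enamine disconnection and uses the chalcone-to-isoflavone rearrangement. It sets out from aldehyde 9, which is condensed with commercial 1-[2,4-bis(benzyloxy)-6-hydroxyphenyl]ethan-1-one (CC(=O)c1c(O)cc(OCc2ccccc2)cc1OCc1ccccc1; KOH, EtOH, rt, Claisen–Schmidt). This should give (E)-1-[2,4-bis(benzyloxy)-6-hydroxyphenyl]-3-[8-(benzyloxy)-2,2-dimethyl-2H-chromen-5-yl]prop-2-en-1-one F1. Oxidative 1,2-aryl migration with Tl(NO3)3·3H2O (trivalent thallium, 1.1 equiv) in MeOH/HC(OMe)3 is expected to give racemic 1-[2,4-bis(benzyloxy)-6-hydroxyphenyl]-2-[8-(benzyloxy)-2,2-dimethyl-2H-chromen-5-yl]-3,3-dimethoxypropan-1-one F2; the benzyloxy group para to the migrating carbon of ring B favours the shift. Warming F2 with HCl in MeOH closes ring C with loss of two molecules of methanol, and the route is rejoined at 16.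

Step 8. The electron-rich arylacetaldehyde may self-condense or oxidise during hydrolysis and handling, and longer acid contact may draw the neighbouring chromene alkene into cyclisation. The fallback avoids the free aldehyde by a Horner–Wittig enamine synthesis and sets out from aldehyde 9. Diphenylphosphine oxide, paraformaldehyde and morpholine 12 (toluene, 80 °C) give 4-[(diphenylphosphoryl)methyl]morpholine F3. F3 is lithiated (n-BuLi, THF, −78 °C) and added to 9 to give 1-[8-(benzyloxy)-2,2-dimethyl-2H-chromen-5-yl]-2-(diphenylphosphoryl)-2-(morpholin-4-yl)ethan-1-ol F4 as a diastereomer mixture. Elimination of diphenylphosphinate with KOtBu (THF, rt) should give the E enamine, so the route is rejoined at 13 and steps 7 to 9 are bypassed.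

Step 11. Hydrogen uptake may not stop cleanly: the pyranone C2=C3 bond may be over-reduced to the isoflavanone, or the hindered chromene alkene may lag behind the debenzylation. The fallback separates the two events and uses no catalyst, and it sets out from 16. Diimide, generated from 2-nitrobenzenesulfonohydrazide and Et3N (CH2Cl2, rt), reduces only the unpolarised chromene alkene and should give 5,7-bis(benzyloxy)-3-[8-(benzyloxy)-2,2-dimethyl-3,4-dihydro-2H-chromen-5-yl]-4H-chromen-4-one F5. The benzyl groups are then removed with BCl3 and pentamethylbenzene as cation scavenger (CH2Cl2, −78 °C), and the route is rejoined at 17.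

Further compounds
F1 | step 10 | (E)-1-[2,4-bis(benzyloxy)-6-hydroxyphenyl]-3-[8-(benzyloxy)-2,2-dimethyl-2H-chromen-5-yl]prop-2-en-1-one | O=C(/C=C/c1ccc(OCc2ccccc2)c2OC(C)(C)C=Cc12)c1c(O)cc(OCc2ccccc2)cc1OCc1ccccc1
F2 | step 10 | 1-[2,4-bis(benzyloxy)-6-hydroxyphenyl]-2-[8-(benzyloxy)-2,2-dimethyl-2H-chromen-5-yl]-3,3-dimethoxypropan-1-one (racemic) | COC(OC)C(C(=O)c1c(O)cc(OCc2ccccc2)cc1OCc1ccccc1)c1ccc(OCc2ccccc2)c2OC(C)(C)C=Cc12
F3 | step 8 | 4-[(diphenylphosphoryl)methyl]morpholine | O=P(CN1CCOCC1)(c1ccccc1)c1ccccc1
F4 | step 8 | 1-[8-(benzyloxy)-2,2-dimethyl-2H-chromen-5-yl]-2-(diphenylphosphoryl)-2-(morpholin-4-yl)ethan-1-ol (diastereomer mixture) | OC(c1ccc(OCc2ccccc2)c2OC(C)(C)C=Cc12)C(N1CCOCC1)P(=O)(c1ccccc1)c1ccccc1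
F5 | step 11 | 5,7-bis(benzyloxy)-3-[8-(benzyloxy)-2,2-dimethyl-3,4-dihydro-2H-chromen-5-yl]-4H-chromen-4-one | CC1(C)CCc2c(-c3coc4cc(OCc5ccccc5)cc(OCc5ccccc5)c4c3=O)ccc(OCc3ccccc3)c2O1
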